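## Retrosynthetic overview

1. The 5-OH is unmasked last from a 5-O-ethyl flavonol. Ring C (O1, C2, C3, C4) is closed by acid cyclodehydration of a 1,3-diketone that arises from a Baker–Venkataraman shift of a 4-(methoxymethoxy)benzoate (ring B) onto a glycolyl ketone (C3 with its oxygen, and C4).
2. The glycolyl group is placed on C4a by lithiation of the only free position of a fully substituted ring A ether and acylation with a glycolic Weinreb amide.
3. Ring A is built by benzannulation of 3-ethoxy-4-prenylcyclobutenone with a prenylated triisopropylsilyl ynol ether. The strategy rests on ring A carrying oxygen at C5, C7 and C8a in strict alternation with carbon substituents at C6, C8 and C4a, the pattern that a 3-alkoxy vinylketene and a siloxyalkyne deliver (C7–C8 and C8a–C4a formed, C6–C7 re-formed on closure).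
4. The cyclobutenone comes from prenylketene and ethoxyacetylene; the ynol ether comes from prenylacetylene by acetylide oxidation and O-silylation.
5. Order of ring formation: ring A (benzannulation), then ring C (pyranone closure); ring B is carried in intact.

Key step: step 7

Remark: locants such as C5, C7 or C8a are the flavone locants of the target throughout. The target has no stereocentre; every sp3 centre that appears on the way forms without control and is erased later, so such compounds are written without configuration. Triethyl orthoacetate, ethoxyacetylene and ethynylmagnesium bromide are taken as purchased.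

## Route

Step 1
Reactants: 1 2-methylbut-3-en-2-ol; 2 triethyl orthoacetate
Product: 3 ethyl 5-methylhex-4-enoate
Conditions: EtCO2H (cat.), neat, 140 °C, EtOH distilled off
Reagents that add atoms: none
Why: Johnson–Claisen rearrangement: the ketene acetal formed from the tertiary allylic alcohol undergoes a [3,3]-sigmatropic shift that should deliver the γ,δ-unsaturated ester with the trisubstituted (prenyl-type) double bond in place.

Step 2
Reactants: 3 ethyl 5-methylhex-4-enoate
Product: 4 5-methylhex-4-enoic acid
Conditions: LiOH, THF/MeOH/H2O, rt; then 1 M HCl, 0 °C, to pH 3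
Reagents that add atoms: lithium hydroxide, [Li+].[OH-]
Why: Ester saponification; the brief, cold acidification should free the acid without acid-catalysed lactonisation onto the trisubstituted alkene.

Step 3
Reactants: 4 5-methylhex-4-enoic acid
Product: 5 5-methylhex-4-enoyl chloride
Conditions: (COCl)2, DMF (cat.), CH2Cl2, 0 °C to rt; concentrate, use crude
Reagents that add atoms: oxalyl chloride, ClC(=O)C(=O)Cl
Why: Acyl chloride formation with oxalyl chloride under Vilsmeier-type catalysis, mild enough that addition of HCl to the alkene should not compete at 0 °C.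

Step 4
Reactants: 5 5-methylhex-4-enoyl chloride; 6 ethoxyacetylene
Product: 8 racemic 3-ethoxy-4-(3-methylbut-2-en-1-yl)cyclobut-2-en-1-one, via prenylketene 7 (not isolated)
Conditions: 6 (2.5 equiv), Et3N (slow addition), Et2O, 0 °C to rt
Reagents that add atoms: none
Why: Dehydrochlorination gives the monoalkylketene, which should undergo the known regioselective [2+2] cycloaddition with the ynol ether (nucleophilic CH terminus to the ketene carbonyl carbon) to the 4-alkyl-3-ethoxycyclobutenone; the C4 centre forms as a racemate and is destroyed in step 7.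

Step 5
Reactants: 9 prenyl bromide; 10 ethynylmagnesium bromide
Product: 11 5-methylhex-4-en-1-yne
Conditions: HC≡CMgBr (1.5 equiv, THF), CuCl (5 mol %), THF, 0 °C to rt; fractional distillation
Reagents that add atoms: none
Why: Copper-catalysed coupling of an alkynyl Grignard reagent with an allylic bromide, expected to occur at the unhindered primary carbon (SN2) rather than at the tertiary terminus, giving the skipped enyne.

Step 6
Reactants: 11 5-methylhex-4-en-1-yne
Product: 14 triisopropyl[(5-methylhex-4-en-1-yn-1-yl)oxy]silane, via lithium acetylide 12 (not isolated), via lithium ynolate 13 (not isolated)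
Conditions: n-BuLi, THF, −78 °C; LiOOt-Bu (from t-BuOOH and LiN(SiMe3)2, THF), −78 to 0 °C; i-Pr3SiOTf, −78 to 0 °C
Reagents that add atoms: tert-butyl hydroperoxide, CC(C)(C)OO; triisopropylsilyl trifluoromethanesulfonate, CC(C)[Si](OS(=O)(=O)C(F)(F)F)(C(C)C)C(C)C
Why: Oxidation of a lithium acetylide with lithium tert-butyl peroxide (electrophilic oxygen transfer) gives the lithium ynolate, which the hindered silyl triflate should trap on oxygen as the isolable silyl ynol ether; deprotonation at −78 °C is selective for the terminal C–H, so the skipped enyne should not isomerise.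

Step 7
Reactants: 8 racemic 3-ethoxy-4-(3-methylbut-2-en-1-yl)cyclobut-2-en-1-one; 14 triisopropyl[(5-methylhex-4-en-1-yn-1-yl)oxy]silane
Product: 19 3-ethoxy-2,6-bis(3-methylbut-2-en-1-yl)-5-[(triisopropylsilyl)oxy]phenol, via ethoxy vinylketene 15 (not isolated), via vinylcyclobutenone 16 (not isolated), via dienylketene 17 (not isolated), via cyclohexadienone 18 (not isolated)
Conditions: 14 (1.3 equiv), toluene (0.2 M), 80 °C then 110 °C, argon
Reagents that add atoms: none
Why: Heat opens cyclobutenone 8 by a four-electron electrocyclic ring opening (the alkyl group turning outward) to the ethoxy vinylketene 15, and the nucleophilic prenyl-bearing carbon of ynol ether 14 adds to its ketene carbonyl carbon in a regiospecific [2+2] cycloaddition that forms C7–C8 and C8a–C4a and gives vinylcyclobutenone 16. A second, reversible four-electron opening gives dienylketene 17, and ring A closes by a thermal six-electron (disrotatory) electrocyclisation that joins the ketene carbon to the diene terminus (C7–C6), after which cyclohexadienone 18 tautomerises to the phenol. The closest known reaction type is the Danheiser benzannulation of cyclobutenones with trialkylsilyl ynol ethers to resorcinol monosilyl ethers; the 3-ethoxy group only adds a third oxygen to the vinylketene. No stereocentre is set: the sp3 centres of 8, 16 and 18 are erased by ring opening and aromatisation. The selectivity needed is the regiochemistry of the ketene–ynol ether addition, which the polarisation of both partners secures (electrophilic ketene carbonyl carbon, nucleophilic carbon β to the silyloxy group), so that oxygen ends up at C5, C7 and C8a with O7 free, O8a silylated and O5 ethylated, and C4a is the only unsubstituted carbon. Of the two dienylketene geometries only the one with the ethoxyvinyl arm turned inward can cyclise, and the reversibility of the opening should funnel material through it.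

Step 8
Reactants: 19 3-ethoxy-2,6-bis(3-methylbut-2-en-1-yl)-5-[(triisopropylsilyl)oxy]phenol
Product: 20 5-ethoxy-2,4-bis(3-methylbut-2-en-1-yl)benzene-1,3-diol
Conditions: n-Bu4NF, THF, 0 °C; aq. NH4Cl
Reagents that add atoms: none
Why: Fluoride-mediated desilylation of the aryl silyl ether, driven by the strong Si–F bond and harmless to the prenyl groups and the ethyl ether.

Step 9
Reactants: 20 5-ethoxy-2,4-bis(3-methylbut-2-en-1-yl)benzene-1,3-diol
Product: 21 1-ethoxy-3,5-bis(methoxymethoxy)-2,4-bis(3-methylbut-2-en-1-yl)benzene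
Conditions: NaH (2.5 equiv), MOMCl (2.5 equiv), DMF, 0 °C to rt
Reagents that add atoms: chloromethyl methyl ether, COCCl
Why: Williamson-type O-alkylation of the bis-phenoxide with MOMCl, placing on O8a and O7 the acetal ethers that direct the lithiation of step 12 and withstand base.

Step 10
Reactants: 22 methyl glycolate
Product: 23 methyl 2-(methoxymethoxy)acetate
Conditions: MOMCl, i-Pr2NEt, CH2Cl2, 0 °C to rt
Reagents that add atoms: chloromethyl methyl ether, COCCl
Why: O-Alkylation of the primary alcohol with MOMCl under amine base (acetal protection), leaving the ester untouched.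

Step 11
Reactants: 23 methyl 2-(methoxymethoxy)acetate
Product: 24 N-methoxy-2-(methoxymethoxy)-N-methylacetamide
Conditions: MeNH(OMe)·HCl, i-PrMgCl, THF, −20 to 0 °C
Reagents that add atoms: N,O-dimethylhydroxylamine hydrochloride, CNOC.Cl
Why: Aminolysis of the ester by the chloromagnesium amide of N,O-dimethylhydroxylamine (Weinreb amide formation), which stops at the amide stage.

Step 12
Reactants: 21 1-ethoxy-3,5-bis(methoxymethoxy)-2,4-bis(3-methylbut-2-en-1-yl)benzene; 24 N-methoxy-2-(methoxymethoxy)-N-methylacetamide
Product: 26 1-[2-ethoxy-4,6-bis(methoxymethoxy)-3,5-bis(3-methylbut-2-en-1-yl)phenyl]-2-(methoxymethoxy)ethan-1-one, via aryllithium 25 (not isolated)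
Conditions: n-BuLi, TMEDA, THF, 0 °C, 1 h; then 24, −78 to 0 °C; aq. NH4Cl
Reagents that add atoms: none
Why: Directed ortho-metalation at the only ring C–H (C4a), activated by the flanking OMOM and OEt groups, followed by acylation with the Weinreb amide, which should deliver the ketone without over-addition.

Step 13
Reactants: 26 1-[2-ethoxy-4,6-bis(methoxymethoxy)-3,5-bis(3-methylbut-2-en-1-yl)phenyl]-2-(methoxymethoxy)ethan-1-one
Product: 27 1-[2-ethoxy-6-hydroxy-4-(methoxymethoxy)-3,5-bis(3-methylbut-2-en-1-yl)phenyl]-2-(methoxymethoxy)ethan-1-one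
Conditions: MgBr2·OEt2 (3 equiv), Et2O/CH2Cl2, 0 °C to rt; aq. NH4Cl
Reagents that add atoms: none
Why: Chelation-controlled acetal cleavage: MgBr2 bound between the ketone oxygen and the ortho OMOM oxygen should remove only that MOM group, sparing the non-chelated aryl MOM ether at O7, the less labile aliphatic MOM ether and, in the absence of protic acid, the prenyl groups.

Step 14
Reactants: 28 methyl 4-hydroxybenzoate
Product: 29 methyl 4-(methoxymethoxy)benzoate
Conditions: MOMCl, i-Pr2NEt, CH2Cl2, 0 °C to rt
Reagents that add atoms: chloromethyl methyl ether, COCCl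
Why: O-Alkylation of the phenol with MOMCl (acetal protection), so that ring B tolerates the strong base of step 17.

Step 15
Reactants: 29 methyl 4-(methoxymethoxy)benzoate
Product: 30 4-(methoxymethoxy)benzoic acid
Conditions: LiOH, THF/MeOH/H2O, rt; then 1 M HCl, 0 °C, to pH 3
Reagents that add atoms: lithium hydroxide, [Li+].[OH-]
Why: Ester saponification; the aryl MOM ether is stable to base and to the brief cold acidification.

Step 16
Reactants: 27 1-[2-ethoxy-6-hydroxy-4-(methoxymethoxy)-3,5-bis(3-methylbut-2-en-1-yl)phenyl]-2-(methoxymethoxy)ethan-1-one; 30 4-(methoxymethoxy)benzoic acid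
Product: 31 3-ethoxy-5-(methoxymethoxy)-2-[(methoxymethoxy)acetyl]-4,6-bis(3-methylbut-2-en-1-yl)phenyl 4-(methoxymethoxy)benzoate
Conditions: DCC, DMAP (cat.), CH2Cl2, rt
Reagents that add atoms: none
Why: Steglich esterification (carbodiimide activation with DMAP acyl transfer) of the hydrogen-bonded ortho-acyl phenol, a neutral method that leaves the MOM ethers and prenyl groups intact.

Step 17
Reactants: 31 3-ethoxy-5-(methoxymethoxy)-2-[(methoxymethoxy)acetyl]-4,6-bis(3-methylbut-2-en-1-yl)phenyl 4-(methoxymethoxy)benzoate
Product: 32 1-[2-ethoxy-6-hydroxy-4-(methoxymethoxy)-3,5-bis(3-methylbut-2-en-1-yl)phenyl]-2-(methoxymethoxy)-3-[4-(methoxymethoxy)phenyl]propane-1,3-dione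
Conditions: LiN(SiMe3)2 (2.5 equiv), THF, −78 to −10 °C; AcOH
Reagents that add atoms: none
Why: Baker–Venkataraman rearrangement: deprotonation α to the ketone and intramolecular O-to-C transfer of the aroyl group through a six-membered transition state should give the 2-alkoxy-1,3-diketone, whose C2 centre is uncontrolled and is lost in step 18.

Step 18
Reactants: 32 1-[2-ethoxy-6-hydroxy-4-(methoxymethoxy)-3,5-bis(3-methylbut-2-en-1-yl)phenyl]-2-(methoxymethoxy)-3-[4-(methoxymethoxy)phenyl]propane-1,3-dione
Product: 35 5-ethoxy-3,7-dihydroxy-2-(4-hydroxyphenyl)-6,8-bis(3-methylbut-2-en-1-yl)-4H-chromen-4-one, via hemiketal 33 (not isolated), via MOM-protected flavone 34 (not isolated)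
Conditions: 3 M aq. HCl/MeOH (1:5), 50 °C, argon
Reagents that add atoms: none
Why: Acid-catalysed cyclodehydration (attack of the C8a phenol on the aroyl carbonyl, 6-exo-trig, then loss of water) closes ring C, and the same medium should solvolyse the three MOM acetals to dimethoxymethane while the ethyl ether at O5 keeps that oxygen from adding to the C6 prenyl group.

Step 19
Reactants: 35 5-ethoxy-3,7-dihydroxy-2-(4-hydroxyphenyl)-6,8-bis(3-methylbut-2-en-1-yl)-4H-chromen-4-one
Product: 36 6,8-diprenylkaempferol, 3,5,7-trihydroxy-2-(4-hydroxyphenyl)-6,8-bis(3-methylbut-2-en-1-yl)-4H-chromen-4-one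
Conditions: MgI2·OEt2 (excess), THF/toluene, 90 °C, argon sweep; then aq. NH4Cl/Na2S2O3
Reagents that add atoms: none
Why: Chelation-assisted ether cleavage: MgI2 bound between the C4 carbonyl and O5 should activate the peri ethyl ether for SN2 attack by iodide (loss of iodoethane), a reaction type known to spare C-prenyl groups and free phenols because no protic acid is present.

## Compound list

1 | 2-methylbut-3-en-2-ol | C=CC(C)(C)O | starting material
2 | triethyl orthoacetate | CCOC(C)(OCC)OCC | starting material
3 | ethyl 5-methylhex-4-enoate | CCOC(=O)CCC=C(C)C | intermediate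
4 | 5-methylhex-4-enoic acid | OC(=O)CCC=C(C)C | intermediate
5 | 5-methylhex-4-enoyl chloride | ClC(=O)CCC=C(C)C | intermediate
6 | ethoxyacetylene (ethoxyethyne) | C#COCC | starting material
7 | prenylketene (5-methylhexa-1,4-dien-1-one) | O=C=CCC=C(C)C | intermediate (not isolated)
8 | 3-ethoxy-4-(3-methylbut-2-en-1-yl)cyclobut-2-en-1-one (racemic) | CCOC1=CC(=O)C1CC=C(C)C | intermediate
9 | prenyl bromide (1-bromo-3-methylbut-2-ene) | CC(C)=CCBr | starting material
10 | ethynylmagnesium bromide | C#C[Mg]Br | starting material
11 | 5-methylhex-4-en-1-yne | C#CCC=C(C)C | intermediate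
12 | (5-methylhex-4-en-1-yn-1-yl)lithium | [Li]C#CCC=C(C)C | intermediate (not isolated)
13 | lithium 5-methylhex-4-en-1-yn-1-olate | [Li]OC#CCC=C(C)C | intermediate (not isolated)
14 | triisopropyl[(5-methylhex-4-en-1-yn-1-yl)oxy]silane | CC(C)=CCC#CO[Si](C(C)C)(C(C)C)C(C)C | intermediate
15 | (3Z)-3-ethoxy-7-methylocta-1,3,6-trien-1-one | O=C=C/C(OCC)=C/CC=C(C)C | intermediate (not isolated)
16 | 4-[(1Z)-1-ethoxy-5-methylhexa-1,4-dien-1-yl]-2-(3-methylbut-2-en-1-yl)-3-[(triisopropylsilyl)oxy]cyclobut-2-en-1-one (racemic) | O=C1C(CC=C(C)C)=C(O[Si](C(C)C)(C(C)C)C(C)C)C1/C(OCC)=C/CC=C(C)C | intermediate (not isolated)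
17 | (3E,5Z)-5-ethoxy-9-methyl-2-(3-methylbut-2-en-1-yl)-3-[(triisopropylsilyl)oxy]deca-1,3,5,8-tetraen-1-one | O=C=C(CC=C(C)C)/C(O[Si](C(C)C)(C(C)C)C(C)C)=C\C(OCC)=C\CC=C(C)C | intermediate (not isolated)
18 | 5-ethoxy-2,6-bis(3-methylbut-2-en-1-yl)-3-[(triisopropylsilyl)oxy]cyclohexa-2,4-dien-1-one (racemic) | O=C1C(CC=C(C)C)=C(O[Si](C(C)C)(C(C)C)C(C)C)C=C(OCC)C1CC=C(C)C | intermediate (not isolated)
19 | 3-ethoxy-2,6-bis(3-methylbut-2-en-1-yl)-5-[(triisopropylsilyl)oxy]phenol | Oc1c(CC=C(C)C)c(O[Si](C(C)C)(C(C)C)C(C)C)cc(OCC)c1CC=C(C)C | intermediate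
20 | 5-ethoxy-2,4-bis(3-methylbut-2-en-1-yl)benzene-1,3-diol | Oc1c(CC=C(C)C)c(O)cc(OCC)c1CC=C(C)C | intermediate
21 | 1-ethoxy-3,5-bis(methoxymethoxy)-2,4-bis(3-methylbut-2-en-1-yl)benzene | COCOc1c(CC=C(C)C)c(OCOC)cc(OCC)c1CC=C(C)C | intermediate
22 | methyl glycolate | COC(=O)CO | starting material
23 | methyl 2-(methoxymethoxy)acetate | COCOCC(=O)OC | intermediate
24 | N-methoxy-2-(methoxymethoxy)-N-methylacetamide | COCOCC(=O)N(C)OC | intermediate
25 | [2-ethoxy-4,6-bis(methoxymethoxy)-3,5-bis(3-methylbut-2-en-1-yl)phenyl]lithium | [Li]c1c(OCC)c(CC=C(C)C)c(OCOC)c(CC=C(C)C)c1OCOC | intermediate (not isolated)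
26 | 1-[2-ethoxy-4,6-bis(methoxymethoxy)-3,5-bis(3-methylbut-2-en-1-yl)phenyl]-2-(methoxymethoxy)ethan-1-one | COCOCC(=O)c1c(OCC)c(CC=C(C)C)c(OCOC)c(CC=C(C)C)c1OCOC | intermediate
27 | 1-[2-ethoxy-6-hydroxy-4-(methoxymethoxy)-3,5-bis(3-methylbut-2-en-1-yl)phenyl]-2-(methoxymethoxy)ethan-1-one | COCOCC(=O)c1c(OCC)c(CC=C(C)C)c(OCOC)c(CC=C(C)C)c1O | intermediate
28 | methyl 4-hydroxybenzoate | COC(=O)c1ccc(O)cc1 | starting material
29 | methyl 4-(methoxymethoxy)benzoate | COCOc1ccc(cc1)C(=O)OC | intermediate
30 | 4-(methoxymethoxy)benzoic acid | COCOc1ccc(cc1)C(=O)O | intermediate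
31 | 3-ethoxy-5-(methoxymethoxy)-2-[(methoxymethoxy)acetyl]-4,6-bis(3-methylbut-2-en-1-yl)phenyl 4-(methoxymethoxy)benzoate | COCOCC(=O)c1c(OCC)c(CC=C(C)C)c(OCOC)c(CC=C(C)C)c1OC(=O)c1ccc(OCOC)cc1 | intermediate
32 | 1-[2-ethoxy-6-hydroxy-4-(methoxymethoxy)-3,5-bis(3-methylbut-2-en-1-yl)phenyl]-2-(methoxymethoxy)-3-[4-(methoxymethoxy)phenyl]propane-1,3-dione (racemic) | COCOC(C(=O)c1ccc(OCOC)cc1)C(=O)c1c(OCC)c(CC=C(C)C)c(OCOC)c(CC=C(C)C)c1O | intermediate
33 | 5-ethoxy-2-hydroxy-3,7-bis(methoxymethoxy)-2-[4-(methoxymethoxy)phenyl]-6,8-bis(3-methylbut-2-en-1-yl)-2,3-dihydro-4H-chromen-4-one (mixture of stereoisomers) | COCOC1C(=O)c2c(OCC)c(CC=C(C)C)c(OCOC)c(CC=C(C)C)c2OC1(O)c1ccc(OCOC)cc1 | intermediate (not isolated)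
34 | 5-ethoxy-3,7-bis(methoxymethoxy)-2-[4-(methoxymethoxy)phenyl]-6,8-bis(3-methylbut-2-en-1-yl)-4H-chromen-4-one | CCOc1c(CC=C(C)C)c(OCOC)c(CC=C(C)C)c2oc(-c3ccc(OCOC)cc3)c(OCOC)c(=O)c12 | intermediate (not isolated)
35 | 5-ethoxy-3,7-dihydroxy-2-(4-hydroxyphenyl)-6,8-bis(3-methylbut-2-en-1-yl)-4H-chromen-4-one | CCOc1c(CC=C(C)C)c(O)c(CC=C(C)C)c2oc(-c3ccc(O)cc3)c(O)c(=O)c12 | intermediate
36 | 6,8-diprenylkaempferol | CC(C)=CCc1c(O)c(CC=C(C)C)c2oc(-c3ccc(O)cc3)c(O)c(=O)c2c1O | target

## Step count and risks

Total step count: 19. Longest linear sequence: 13 steps (steps 1–4, 7–9, 12, 13, 16–19).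

The three steps most likely to fail:

1. Step 19, cleavage of the C5 ethyl ether. Iodide attack on an ethyl carbon is much slower than on a methyl carbon, and magnesium may be held at the 3-hydroxy-4-keto site so that the activating C4=O/O5 chelate forms poorly. Long heating may then let a freed hydroxyl add to a neighbouring prenyl double bond, or let iodoethane re-alkylate a phenoxide. The fallback sets out from 35 and comes back at 36. The three free hydroxyls of 35 would be acetylated (Ac2O, pyridine, DMAP) to 4-[3,7-bis(acetyloxy)-5-ethoxy-6,8-bis(3-methylbut-2-en-1-yl)-4-oxo-4H-chromen-2-yl]phenyl acetate F1. This removes the competing chelation site and every phenol that could cyclise onto a prenyl group. The stronger boron Lewis acid BCl3 (CH2Cl2, −78 to 0 °C) should then cleave the peri ether through the C4=O/O5 boron chelate with loss of chloroethane, giving 4-[3,7-bis(acetyloxy)-5-hydroxy-6,8-bis(3-methylbut-2-en-1-yl)-4-oxo-4H-chromen-2-yl]phenyl acetate F2. Methanolysis of the three acetates (K2CO3, MeOH, 0 °C, argon, then AcOH) returns to 36.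

2. Step 7, the benzannulation. The vinylogous-ester character of 8 may make its ring opening slow, so that thermal decomposition of the ynol ether, ketene dimerisation or acylation of the product phenol by the vinylketene competes. The fallback exchanges the roles of the partners; it sets out from 5 and 14 (with 6) and comes back at 20. Ketene 7, generated from 5 with Et3N in the presence of 14, should give by [2+2] cycloaddition the more strained, fully substituted 2,4-bis(3-methylbut-2-en-1-yl)-3-[(triisopropylsilyl)oxy]cyclobut-2-en-1-one F3. Heating F3 with an excess of the thermally simpler ethoxyacetylene 6 (toluene, sealed vessel, 80–100 °C) is the original alkoxyacetylene form of the Danheiser benzannulation and should give 5-ethoxy-2,4-bis(3-methylbut-2-en-1-yl)-3-[(triisopropylsilyl)oxy]phenol F4. In F4 the silyl group sits on O7 and the free hydroxyl on O8a; desilylation with n-Bu4NF gives diol 20, and the route continues at step 9.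

3. Step 18, ring C closure with global MOM removal. Under protic acid the freed 7-OH may add to a neighbouring prenyl double bond (chroman formation), or HCl or MeOH may add across the trisubstituted alkenes, before the last acetal is solvolysed. The fallback avoids Brønsted acid and runs in two stages; it sets out from 32 and comes back at 35. Diketone 32 would be cyclodehydrated under base (DBU, pyridine, 80–90 °C; hemiketal formation, then E1cB loss of water) and the MOM-protected flavone 34 isolated. The three acetals would then be cleaved with ZnBr2 and n-PrSH (CH2Cl2, 0 °C), where the thiol traps the methoxymethyl cation, giving 35. No compound outside the list arises (F0).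

## Further compounds

F1 | step 19 | 4-[3,7-bis(acetyloxy)-5-ethoxy-6,8-bis(3-methylbut-2-en-1-yl)-4-oxo-4H-chromen-2-yl]phenyl acetate | CCOc1c(CC=C(C)C)c(OC(C)=O)c(CC=C(C)C)c2oc(-c3ccc(OC(C)=O)cc3)c(OC(C)=O)c(=O)c12
F2 | step 19 | 4-[3,7-bis(acetyloxy)-5-hydroxy-6,8-bis(3-methylbut-2-en-1-yl)-4-oxo-4H-chromen-2-yl]phenyl acetate | CC(=O)Oc1ccc(cc1)-c1oc2c(CC=C(C)C)c(OC(C)=O)c(CC=C(C)C)c(O)c2c(=O)c1OC(C)=O
F3 | step 7 | 2,4-bis(3-methylbut-2-en-1-yl)-3-[(triisopropylsilyl)oxy]cyclobut-2-en-1-one (racemic) | O=C1C(CC=C(C)C)=C(O[Si](C(C)C)(C(C)C)C(C)C)C1CC=C(C)C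
F4 | step 7 | 5-ethoxy-2,4-bis(3-methylbut-2-en-1-yl)-3-[(triisopropylsilyl)oxy]phenol | Oc1cc(OCC)c(CC=C(C)C)c(O[Si](C(C)C)(C(C)C)C(C)C)c1CC=C(C)C
F0 | step 18 | none | none
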